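**Retrosynthetic overview**
1. The target is opened to its valence isomer, a humulane-type (2E,8E,10Z)-cycloundeca-2,8,10-trienone that already carries the OH, the angelate and the isovalerate. The forward reaction is a transannular crossed [2+2] forming C2–C8 and C3–C9.
2. The macrocycle comes from an acyclic (Z)-β-iodoenone with a terminal vinyl group, closed at C9–C10 by an intramolecular Heck reaction.
3. The oxygen triad comes from selective angeloylation, Ti-mediated opening of a 2,3-epoxy alcohol by isovaleric acid (inversion), Shi epoxidation, and Brown reverse prenylation (carbinol, CMe2 and vinyl in one step).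
4. The carbon chain comes from ynone hydroiodination, a Weinreb/propynyl ketone synthesis, and Wittig C2 homologation of ethyl 3-methyl-4-oxocrotonate.
5. Ring order: the eleven-membered ring forms first, then the cyclobutane, cyclohexenone and cycloheptane rings form together in the last step.

Assumption: all numbered starting materials and the reagents named under Conditions are bought; locants in 10–17 follow the dodecane chain, in 18 the cycloundecane ring (C1 = C=O), and in 19 the longipinane skeleton.

**Step 1**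
Reactants: 1 ethyl (2E)-3-methyl-4-oxobut-2-enoate; 2 (triphenylphosphoranylidene)acetaldehyde
Product: 3 ethyl (2E,4E)-3-methyl-6-oxohexa-2,4-dienoate
Conditions: toluene, 80 °C
Reagents that add atoms: none
Why: Wittig olefination with the stabilised formyl ylide (1.05 equiv) adds two carbons and gives the new C4=C5 alkene E, while the less electrophilic dienal product and the enoate do not react further.

**Step 2**
Reactants: 3 ethyl (2E,4E)-3-methyl-6-oxohexa-2,4-dienoate; 4 (3-methylbut-2-en-1-yl)magnesium chloride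
Product: 7 ethyl (2E,4E,6R)-6-hydroxy-3,7,7-trimethylnona-2,4,8-trienoate, via prenyldiisopinocampheylborane 5 (not isolated), via borinate ester 6 (not isolated)
Conditions: (−)-Ipc2BOMe, 4, Et2O, −78 to 25 °C; 3, −78 °C; NaBO3·4H2O, THF/H2O, 25 °C
Reagents that add atoms: none
Why: Brown asymmetric reverse prenylation (allylboration) runs through a chair Zimmerman–Traxler transition state with γ-attack, which builds the CMe2–vinyl quaternary carbon, and the isopinocampheyl groups derived from (+)-α-pinene select the aldehyde face that gives the 6R carbinol (future C7), the aldehyde reacting far faster than the enoate.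

**Step 3**
Reactants: 7 ethyl (2E,4E,6R)-6-hydroxy-3,7,7-trimethylnona-2,4,8-trienoate; 8 prop-1-yn-1-ylmagnesium bromide
Product: 10 (5E,7E,9R)-9-hydroxy-6,10,10-trimethyldodeca-5,7,11-trien-2-yn-4-one, via Weinreb amide 9 (not isolated)
Conditions: MeNH(OMe)·HCl, iPrMgCl, THF, −20 °C; then 8, 0 to 25 °C; aq. NH4Cl
Reagents that add atoms: none
Why: This is a Weinreb ketone synthesis run in one flask, in which the magnesium amide converts the ester to the amide, the chelated tetrahedral adduct of the alkynyl Grignard reagent stops at the ketone stage, the carbinol is only carried as its alkoxide, and no stereocentre is touched.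

**Step 4**
Reactants: 10 (5E,7E,9R)-9-hydroxy-6,10,10-trimethyldodeca-5,7,11-trien-2-yn-4-one
Product: 11 (2Z,5E,7E,9R)-9-hydroxy-2-iodo-6,10,10-trimethyldodeca-2,5,7,11-tetraen-4-one
Conditions: NaI, AcOH, 25 °C
Reagents that add atoms: sodium iodide, [Na+].[I-]
Why: In this conjugate hydroiodination of an ynone, iodide adds to the β-carbon and the allenol is protonated on the side away from iodine, so the kinetic (Z)-β-iodoenone (I cis to C=O) forms, which fixes the later ring alkene geometry.

**Step 5**
Reactants: 11 (2Z,5E,7E,9R)-9-hydroxy-2-iodo-6,10,10-trimethyldodeca-2,5,7,11-tetraen-4-one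
Product: 12 (2Z,5E,7R,8R,9S)-7,8-epoxy-9-hydroxy-2-iodo-6,10,10-trimethyldodeca-2,5,11-trien-4-one
Conditions: D-fructose-derived Shi ketone (30 mol %), KHSO5 (as 2KHSO5·KHSO4·K2SO4), K2CO3, Bu4NHSO4, MeCN/CH2(OMe)2/aq. Na2B4O7 buffer, 0 °C
Reagents that add atoms: potassium peroxymonosulfate, [K+].[O-]S(=O)(=O)OO
Why: In the Shi asymmetric epoxidation the chiral dioxirane attacks only the trans-disubstituted C7=C8 alkene (the terminal vinyl group and the carbonyl-bound alkenes are poor substrates, and the β,β-disubstituted iodoenone should survive the cold buffer), and its spiro transition state gives the (7R,8R)-epoxide, in line with the threo preference of the allylic OH held opposite the tert-alkyl group.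

**Step 6**
Reactants: 12 (2Z,5E,7R,8R,9S)-7,8-epoxy-9-hydroxy-2-iodo-6,10,10-trimethyldodeca-2,5,11-trien-4-one; 13 3-methylbutanoic acid
Product: 14 (2Z,5E,7S,8R,9S)-8,9-dihydroxy-2-iodo-6,10,10-trimethyl-4-oxododeca-2,5,11-trien-7-yl 3-methylbutanoate
Conditions: 13, Ti(OiPr)4 (1.5 equiv), CH2Cl2, 25 °C
Reagents that add atoms: none
Why: In this Sharpless-type Ti(OiPr)4-mediated opening of a 2,3-epoxy alcohol, titanium binds the carbinol and epoxide oxygens and the carboxylate attacks the distal allylic C7 by SN2 with inversion (7R to 7S), which leaves C8 untouched and places the isovalerate directly on the future C9.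

**Step 7**
Reactants: 14 (2Z,5E,7S,8R,9S)-8,9-dihydroxy-2-iodo-6,10,10-trimethyl-4-oxododeca-2,5,11-trien-7-yl 3-methylbutanoate; 15 (2Z)-2-methylbut-2-enoic acid (angelic acid)
Product: 17 (2Z,5E,7S,8R,9S)-9-hydroxy-2-iodo-6,10,10-trimethyl-7-(3-methylbutanoyloxy)-4-oxododeca-2,5,11-trien-8-yl (2Z)-2-methylbut-2-enoate, via mixed anhydride 16 (not isolated)
Conditions: 15, 2,4,6-Cl3C6H2COCl, Et3N, toluene, 25 °C; then 14, 75 °C
Reagents that add atoms: none
Why: Yamaguchi-type mixed-anhydride esterification without a nucleophilic catalyst keeps the angelate Z, and the 8-OH is acylated in preference to the neopentyl 9-OH next to CMe2, so no protecting group is needed.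

**Step 8**
Reactants: 17 (2Z,5E,7S,8R,9S)-9-hydroxy-2-iodo-6,10,10-trimethyl-7-(3-methylbutanoyloxy)-4-oxododeca-2,5,11-trien-8-yl (2Z)-2-methylbut-2-enoate
Product: 18 (2E,4S,5R,6S,8E,10Z)-6-hydroxy-3,7,7,10-tetramethyl-4-(3-methylbutanoyloxy)-1-oxocycloundeca-2,8,10-trien-5-yl (2Z)-2-methylbut-2-enoate
Conditions: Pd(OAc)2 (20 mol %), Ag2CO3, DMF (1 mM), 60 °C
Reagents that add atoms: none
Why: In this intramolecular Heck macrocyclisation, zerovalent palladium inserts into the (Z)-C–I bond with retention, the alkenyl group adds to the free CH2 terminus of the neopentyl vinyl group, and syn β-hydride elimination (the quaternary carbon offers no other β-hydrogen) gives only the (8E,10Z)-diene, in analogy to palladium-mediated closures of the humulene ring next to its CMe2 group.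

**Step 9**
Reactants: 18 (2E,4S,5R,6S,8E,10Z)-6-hydroxy-3,7,7,10-tetramethyl-4-(3-methylbutanoyloxy)-1-oxocycloundeca-2,8,10-trien-5-yl (2Z)-2-methylbut-2-enoate
Product: 19 (4R,5S,7S,8R,9S,10R,11R)-7-hydroxy-9-(3-methylbutanoyloxy)-1-oxolongipin-2-en-8-yl (2Z)-2-methylbut-2-enoate (target)
Conditions: [Ir(dF(CF3)ppy)2(dtbbpy)]PF6 (2 mol %), 450 nm LED, degassed MeCN (2 mM), 20 °C
Reagents that add atoms: none
Why: Proposed new method: triplet energy transfer (about 61 kcal/mol, enough for the cross-conjugated trienone but not for the angelate or the enone of 19) gives the twisted dienone triplet, whose neopentyl terminus C8 bonds to C2 to give a cis-fused six/seven-membered 1,4-biradical (tertiary radical at C3, oxapentadienyl radical at C9) that closes C3–C9, so the cyclobutane, cyclohexenone and cycloheptane rings arise at once; the other pairing (C8–C3/C9–C2) would join a neopentyl carbon to a fully substituted one, a trans-fused biradical cannot close and falls back to 18, the four-carbon bridge forces CMe2 and C4 onto one cyclobutane face (sets C5 and C10 of 19), and C9 reaches C3 anti to the C4–O bond with C5 lying in the alkene plane (sets C4, C10 and C11 of 19 relative to the triad); the closest known reaction types are the transannular enone–olefin [2+2] photocycloaddition of cyclodeca-1,6-dienones to tricyclo[4.4.0.0(2,8)]decanones and the visible-light crossed [2+2] of 2-vinylaryl enones to bicyclo[3.1.1]heptanones.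

**Compound list**
1 | ethyl (2E)-3-methyl-4-oxobut-2-enoate | CCOC(=O)/C=C(\C)C=O | starting material
2 | (triphenylphosphoranylidene)acetaldehyde | O=CC=P(c1ccccc1)(c1ccccc1)c1ccccc1 | starting material
3 | ethyl (2E,4E)-3-methyl-6-oxohexa-2,4-dienoate | CCOC(=O)/C=C(\C)/C=C/C=O | intermediate
4 | (3-methylbut-2-en-1-yl)magnesium chloride | CC(C)=CC[Mg]Cl | starting material
5 | prenyldiisopinocampheylborane (Ipc from (+)-α-pinene) | CC(C)=CCB([C@H]1[C@H](C)[C@H]2C[C@@H](C1)C2(C)C)[C@H]1[C@H](C)[C@H]2C[C@@H](C1)C2(C)C | intermediate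
6 | diisopinocampheylborinate ester of 7 | CCOC(=O)/C=C(\C)/C=C/[C@@H](OB([C@H]1[C@H](C)[C@H]2C[C@@H](C1)C2(C)C)[C@H]1[C@H](C)[C@H]2C[C@@H](C1)C2(C)C)C(C)(C)C=C | intermediate
7 | ethyl (2E,4E,6R)-6-hydroxy-3,7,7-trimethylnona-2,4,8-trienoate | CCOC(=O)/C=C(\C)/C=C/[C@@H](O)C(C)(C)C=C | intermediate
8 | prop-1-yn-1-ylmagnesium bromide | CC#C[Mg]Br | starting material
9 | (2E,4E,6R)-6-hydroxy-N-methoxy-N,3,7,7-tetramethylnona-2,4,8-trienamide | CON(C)C(=O)/C=C(\C)/C=C/[C@@H](O)C(C)(C)C=C | intermediate
10 | (5E,7E,9R)-9-hydroxy-6,10,10-trimethyldodeca-5,7,11-trien-2-yn-4-one | CC#CC(=O)/C=C(\C)/C=C/[C@@H](O)C(C)(C)C=C | intermediate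
11 | (2Z,5E,7E,9R)-9-hydroxy-2-iodo-6,10,10-trimethyldodeca-2,5,7,11-tetraen-4-one | C/C(I)=C/C(=O)/C=C(\C)/C=C/[C@@H](O)C(C)(C)C=C | intermediate
12 | (2Z,5E,7R,8R,9S)-7,8-epoxy-9-hydroxy-2-iodo-6,10,10-trimethyldodeca-2,5,11-trien-4-one | C/C(I)=C/C(=O)/C=C(\C)[C@H]1O[C@@H]1[C@@H](O)C(C)(C)C=C | intermediate
13 | 3-methylbutanoic acid (isovaleric acid) | CC(C)CC(=O)O | starting material
14 | (2Z,5E,7S,8R,9S)-8,9-dihydroxy-2-iodo-6,10,10-trimethyl-4-oxododeca-2,5,11-trien-7-yl 3-methylbutanoate | C/C(I)=C/C(=O)/C=C(\C)[C@H](OC(=O)CC(C)C)[C@H](O)[C@@H](O)C(C)(C)C=C | intermediate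
15 | (2Z)-2-methylbut-2-enoic acid (angelic acid) | C/C=C(/C)C(=O)O | starting material
16 | angelic 2,4,6-trichlorobenzoic anhydride | C/C=C(/C)C(=O)OC(=O)c1c(Cl)cc(Cl)cc1Cl | intermediate
17 | (2Z,5E,7S,8R,9S)-9-hydroxy-2-iodo-6,10,10-trimethyl-7-(3-methylbutanoyloxy)-4-oxododeca-2,5,11-trien-8-yl (2Z)-2-methylbut-2-enoate | C/C(I)=C/C(=O)/C=C(\C)[C@H](OC(=O)CC(C)C)[C@H](OC(=O)/C(C)=C\C)[C@@H](O)C(C)(C)C=C | intermediate
18 | (2E,4S,5R,6S,8E,10Z)-6-hydroxy-3,7,7,10-tetramethyl-4-(3-methylbutanoyloxy)-1-oxocycloundeca-2,8,10-trien-5-yl (2Z)-2-methylbut-2-enoate | O=C1/C=C(\C)[C@H](OC(=O)CC(C)C)[C@H](OC(=O)/C(C)=C\C)[C@@H](O)C(C)(C)/C=C/C(C)=C\1 | intermediate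
19 | (4R,5S,7S,8R,9S,10R,11R)-8-angeloyloxy-7-hydroxy-9-isovaleroyloxylongipin-2-en-1-one | C/C=C(/C)C(=O)O[C@@H]1[C@@H](O)C(C)(C)[C@@H]2[C@H]3C(=O)C=C(C)[C@@H]2[C@@]3(C)[C@@H]1OC(=O)CC(C)C | target

**Totals:** 9 steps in all; the longest linear sequence is 9 steps (1 to 19).

**Steps most likely to fail**

Step 9. The regiochemistry and face selectivity of this transannular closure have no direct precedent on an eleven-membered trienone. The fallback sets out from diol 14 and locks the four-carbon bridge before any ring is closed. 2,2-Dimethoxypropane and PPTS tie the 8- and 9-oxygens into a trans-dioxolane, the 8,9-acetonide F1. Heck closure as in step 8 gives the locked macrocycle F2, whose dioxolane holds the C4–C5–C6–C7 torsion near the gauche value found in the product. Sensitised irradiation as in step 9 gives the tricyclic acetonide F3, and aqueous acetic acid frees the tricyclic 7,8-diol F4. Mixed anhydride 16 then acylates the 8-OH of the rigid tricycle, because the 7-OH is neopentyl, and the sequence comes back to the route at 19.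

Step 8. The eleven-membered ring may not close at C9–C10, and the allylic ester is exposed to zerovalent palladium. The fallback sets out from 17 and moves the ring-closing bond. Stille coupling with tributyl(vinyl)stannane (PdCl2(MeCN)2, DMF, 25 °C) replaces iodine by vinyl with retention and gives the vinyl pentaene F5. Ring-closing metathesis (second-generation Hoveyda–Grubbs catalyst, 1,4-benzoquinone, toluene, 0.5 mM, 80 °C) then forms C8=C9 instead, and the sequence comes back to the route at 18.

Step 7. The risks are 8-OH versus 9-OH selectivity, acyl migration at 75 °C, and angelate-to-tiglate isomerisation. The fallback sets out from 14 and builds the angelate double bond after a cold acylation. 2-(Diphenoxyphosphoryl)propanoic acid with DCC and catalytic DMAP in CH2Cl2 at −20 °C gives the 8-O-phosphonopropionate F6. An Ando-type Z-selective Horner–Wadsworth–Emmons reaction with acetaldehyde (NaI, DBU, THF, −20 to 0 °C) installs the (Z)-2-methylbut-2-enoate, and the sequence comes back to the route at 17.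

**Further compounds**
F1 | step 9 | 8,9-acetonide (8,9-O-isopropylidene derivative of 14) | C/C(I)=C/C(=O)/C=C(\C)[C@H](OC(=O)CC(C)C)[C@@H]1OC(C)(C)O[C@H]1C(C)(C)C=C
F2 | step 9 | locked macrocycle (5,6-O-isopropylidene analogue of 18, 4-isovalerate kept) | O=C1/C=C(\C)[C@H](OC(=O)CC(C)C)[C@@H]2OC(C)(C)O[C@H]2C(C)(C)/C=C/C(C)=C\1
F3 | step 9 | tricyclic acetonide (7,8-O-isopropylidene-9-isovaleroyloxylongipin-2-en-1-one) | CC1(C)O[C@@H]2[C@@H](O1)C(C)(C)[C@@H]3[C@H]4C(=O)C=C(C)[C@@H]3[C@@]4(C)[C@@H]2OC(=O)CC(C)C
F4 | step 9 | tricyclic 7,8-diol (7,8-dihydroxy-9-isovaleroyloxylongipin-2-en-1-one) | O[C@@H]1[C@@H](O)C(C)(C)[C@@H]2[C@H]3C(=O)C=C(C)[C@@H]2[C@@]3(C)[C@@H]1OC(=O)CC(C)C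
F5 | step 8 | vinyl pentaene (17 with I replaced by CH=CH2, Z retained) | C=C/C(C)=C\C(=O)/C=C(\C)[C@H](OC(=O)CC(C)C)[C@H](OC(=O)/C(C)=C\C)[C@@H](O)C(C)(C)C=C
F6 | step 7 | 8-O-phosphonopropionate (8-O-[2-(diphenoxyphosphoryl)propanoyl] derivative of 14) | C/C(I)=C/C(=O)/C=C(\C)[C@H](OC(=O)CC(C)C)[C@H](OC(=O)C(C)P(=O)(Oc1ccccc1)Oc1ccccc1)[C@@H](O)C(C)(C)C=C
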